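**Retrosynthetic overview**
1. Target 22 comes from one hydrogenolysis of 21, which carries 16 benzyl ethers, a bromine cap on C8 of unit 4 and a 1,3-xylylene strap between O3 of unit 1 and O3 of unit 2.
2. The two all-cis units (1 and 2) are not made by flavan C4-cation coupling. Each pyran ring is built on the central phloroglucinol ring by a phenol + α-alkoxy-enone annulation to a 4-aryl-4H-chromene (C4 set by a chiral acid), then reduced from the face opposite the C4 aryl group.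
3. Key step (step 13): the second annulation runs through the strap, so the pyran ring of unit 2 and a 14-membered ring form in one operation; ionic hydrogenation in the same flask then sets C2 and C3 of units 1 and 2.
4. Bis-ketone 14 supplies C2–C3 of both new units; aldehyde 16 (from 3,5-bis(benzyloxy)phenol) becomes the central ring.
5. Units 3 and 4 come from (−)-epicatechin by a halogen-capped 4β→6 coupling. Ring order: pyran rings of units 3 and 4 (chiral pool), pyran ring of unit 1 (step 11), then pyran ring of unit 2 plus the strap macrocycle (step 13).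

**Assumption.** The SMILES is read literally (unit 1 (2R,3R,4R) all-cis, unit 2 (2S,3S,4R) all-cis of ent-epicatechin type, unit 3 (2R,3R,4S), unit 4 (2R,3R)), and in each enone annulation the chiral acid is used as the enantiomer that delivers the drawn C4 configuration; the sense is checked on 18. In the quinone methide fallback the (R)-acid is taken to give the C4 configuration drawn for unit 1, and the antipodes are exchanged if that check shows it is the other way round.

**Route**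

Step 1
Reactants: 1 (−)-epicatechin
Product: 2 5,7,3',4'-tetra-O-benzyl-(−)-epicatechin
Conditions: BnBr (4.4 equiv), K2CO3, DMF, 0 °C to rt
Reagents that add atoms: benzyl bromide, BrCc1ccccc1
Why: Williamson etherification of the four phenols, the much less acidic 3-OH staying free under carbonate and no stereocentre being touched.

Step 2
Reactants: 2 5,7,3',4'-tetra-O-benzyl-(−)-epicatechin
Product: 3 8-iodo-5,7,3',4'-tetra-O-benzyl-(−)-epicatechin
Conditions: N-iodosuccinimide (1.05 equiv), DMF, 0 °C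
Reagents that add atoms: N-iodosuccinimide, O=C1CCC(=O)N1I
Why: Electrophilic aromatic iodination goes to C8, the most nucleophilic ring-A position of benzylated flavan-3-ols (as in their C8 bromination), and the iodide serves later as cap and as formyl handle.

Step 3
Reactants: 3 8-iodo-5,7,3',4'-tetra-O-benzyl-(−)-epicatechin
Product: 4 (2R,3R,4S)-8-iodo-4-(2-ethoxyethoxy)-5,7,3',4'-tetra-O-benzylepicatechin (4β-alkoxy)
Conditions: DDQ (2,3-dichloro-5,6-dicyano-1,4-benzoquinone, 2 equiv), 2-ethoxyethanol (5 equiv), CH2Cl2, rt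
Reagents that add atoms: 2-ethoxyethanol, CCOCCO
Why: Benzylic oxidation by hydride abstraction at C4 gives the ring-A-stabilised cation, which the alcohol captures trans to the 3-hydroxyl (4β), the usual outcome for 2,3-cis flavans.

Step 4
Reactants: 2 5,7,3',4'-tetra-O-benzyl-(−)-epicatechin
Product: 5 8-bromo-5,7,3',4'-tetra-O-benzyl-(−)-epicatechin
Conditions: N-bromosuccinimide (1.0 equiv), CH2Cl2, −78 to 0 °C
Reagents that add atoms: N-bromosuccinimide, O=C1CCC(=O)N1Br
Why: C8-selective electrophilic bromination, the bromine blocking C8 so that the next C–C bond must form at C6.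

Step 5
Reactants: 4 (2R,3R,4S)-8-iodo-4-(2-ethoxyethoxy)-5,7,3',4'-tetra-O-benzylepicatechin; 5 8-bromo-5,7,3',4'-tetra-O-benzyl-(−)-epicatechin (3 equiv)
Product: 6 [8-iodo-5,7,3',4'-tetra-O-benzylepicatechin]-(4β→6)-[8-bromo-5,7,3',4'-tetra-O-benzylepicatechin]
Conditions: Me3SiOTf (0.2 equiv), CH2Cl2, −78 to −40 °C, slow addition of 4
Reagents that add atoms: none
Why: Lewis-acid ionisation of the C4 ether and Friedel–Crafts capture by C6, the only free ring-A carbon of 5 (halogen-capped interflavan coupling), the nucleophile entering trans to the 3-hydroxyl of the 2,3-cis cation so that C4 of unit 3 is set 4β (4S), while the C8 halogens exclude 4→8 coupling and the excess of 5 with slow addition of 4 suppresses attack by the free C6 of 4 on its own cation.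

Step 6
Reactants: 6 [8-iodo-5,7,3',4'-tetra-O-benzylepicatechin]-(4β→6)-[8-bromo-5,7,3',4'-tetra-O-benzylepicatechin]
Product: 8 [8-formyl-5,7,3',4'-tetra-O-benzylepicatechin]-(4β→6)-[8-bromo-5,7,3',4'-tetra-O-benzylepicatechin], via arylmagnesium 7 (not isolated)
Conditions: i-PrMgCl·LiCl (3.5 equiv), THF, −20 °C; DMF; aq NH4Cl
Reagents that add atoms: N,N-dimethylformamide, CN(C)C=O
Why: After deprotonation of the two hydroxyls, iodine–magnesium exchange takes the aryl iodide and leaves the electron-rich aryl bromide, and the arylmagnesium is formylated by DMF (Bouveault-type formylation) with no stereocentre touched.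

Step 7
Reactants: 9 1,3-bis(bromomethyl)benzene; 10 2-hydroxy-N-methoxy-N-methylacetamide (2.2 equiv)
Product: 11 2,2'-[1,3-phenylenebis(methyleneoxy)]bis(N-methoxy-N-methylacetamide)
Conditions: NaH, THF, 0 °C to rt
Reagents that add atoms: none
Why: Double Williamson etherification of the benzylic dibromide by the sodium alkoxide of the Weinreb amide.

Step 8
Reactants: 11 2,2'-[1,3-phenylenebis(methyleneoxy)]bis(N-methoxy-N-methylacetamide); 12 4-bromo-1,2-bis(benzyloxy)benzene (2.6 equiv)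
Product: 14 1,3-bis({2-[3,4-bis(benzyloxy)phenyl]-2-oxoethoxy}methyl)benzene (bis-ketone strap), via Grignard reagent 13 (not isolated)
Conditions: Mg, THF, 40 °C; then 11, 0 °C; aq HCl
Reagents that add atoms: none
Why: Weinreb ketone synthesis, the chelated tetrahedral intermediate stopping each amide at the ketone stage.

Step 9
Reactants: 15 3,5-bis(benzyloxy)phenol
Product: 16 2,6-bis(benzyloxy)-4-hydroxybenzaldehyde
Conditions: POCl3 (1.2 equiv), DMF, 0 °C to rt; H2O
Reagents that add atoms: N,N-dimethylformamide, CN(C)C=O; water, O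
Why: Vilsmeier–Haack formylation of a 3,5-dialkoxyphenol goes mainly para to the hydroxyl (between the two ether groups), as with 3,5-dimethoxyphenol, and the minor ortho isomer is removed by chromatography.

Step 10
Reactants: 16 2,6-bis(benzyloxy)-4-hydroxybenzaldehyde; 14 1,3-bis({2-[3,4-bis(benzyloxy)phenyl]-2-oxoethoxy}methyl)benzene (3 equiv)
Product: 17 (Z)-3-[2,6-bis(benzyloxy)-4-hydroxyphenyl]-1-[3,4-bis(benzyloxy)phenyl]-2-{[3-({2-[3,4-bis(benzyloxy)phenyl]-2-oxoethoxy}methyl)phenyl]methoxy}prop-2-en-1-one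
Conditions: HCl (4 M in dioxane, 1 equiv), EtOH/THF, 40 °C
Reagents that add atoms: none
Why: Acid-mediated Claisen–Schmidt (crossed aldol) condensation with loss of water, which tolerates the free para-hydroxyl, with excess 14 limiting reaction to one ketone and the (Z)-enone (aryl trans to aroyl) being the thermodynamic isomer.

Step 11
Reactants: 17 (Z)-3-[2,6-bis(benzyloxy)-4-hydroxyphenyl]-1-[3,4-bis(benzyloxy)phenyl]-2-{[3-({2-[3,4-bis(benzyloxy)phenyl]-2-oxoethoxy}methyl)phenyl]methoxy}prop-2-en-1-one; 15 3,5-bis(benzyloxy)phenol (3 equiv)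
Product: 18 (4R)-5,7-bis(benzyloxy)-2-[3,4-bis(benzyloxy)phenyl]-4-[2,6-bis(benzyloxy)-4-hydroxyphenyl]-3-{[3-({2-[3,4-bis(benzyloxy)phenyl]-2-oxoethoxy}methyl)phenyl]methoxy}-4H-chromene
Conditions: 3,3'-bis(2,4,6-triisopropylphenyl)-1,1'-binaphthyl-2,2'-diyl N-(trifluoromethanesulfonyl)phosphoramide (10 mol %, the enantiomer that gives (4R)-18), 5 Å molecular sieves, toluene, 40 °C
Reagents that add atoms: none
Why: Proposed new method: the chiral Brønsted acid hydrogen-bonds the enone carbonyl and the OH of phenol 15, so the ortho carbon of 15 adds to one face of the enone β-carbon (this sets C4 of unit 1), after which the phenol oxygen closes onto the ketone and water is lost to give the 3-alkoxy-4H-chromene (para attack cannot cyclise and reverts); the closest known chemistry is the chiral-acid or bifunctional-catalyst Friedel–Crafts alkylation/cyclodehydration of naphthols and electron-rich phenols with enones to 4-aryl-4H-chromenes.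

Step 12
Reactants: 18 (4R)-3-alkoxy-4-aryl-4H-chromene of unit 1 bearing the free central phenol and the pendant strap ketone; 8 [8-formyl-5,7,3',4'-tetra-O-benzylepicatechin]-(4β→6)-[8-bromo-5,7,3',4'-tetra-O-benzylepicatechin] (1.1 equiv)
Product: 19 (Z)-α-alkoxy enone in which the OCH2 carbon of the strap ketone of 18 is joined by a C=C bond to the former aldehyde carbon on C8 of unit 3
Conditions: KOH, EtOH/THF, rt to 40 °C
Reagents that add atoms: none
Why: Base-mediated Claisen–Schmidt condensation (loss of water) of the remaining aryl ketone, whose only enolisable position is the OCH2 group, with the non-enolisable aldehyde, the enol ether and C4 stereocentre of 18 and the flavan stereocentres of 8 being inert to hydroxide.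

Step 13
Reactants: 19 (Z)-α-alkoxy enone joining chromene 18 through its strap to C8 of unit 3
Product: 21 strap-bridged hexadeca-O-benzyl 8-bromo tetramer (units 1 and 2 all-cis as in 22; 3-OH of units 3 and 4 free), via macrocyclic bis-chromene 20 (not isolated)
Conditions: 3,3'-bis(2,4,6-triisopropylphenyl)-1,1'-binaphthyl-2,2'-diyl N-(trifluoromethanesulfonyl)phosphoramide (20 mol %, with the enantiomer chosen for the C4 configuration drawn for unit 2 of 20), 5 Å molecular sieves, toluene (2 mM), 40 °C; then CH2Cl2, Et3SiH (10 equiv), CF3CO2H (20 equiv), −40 °C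
Reagents that add atoms: none
Why: Proposed new method: the annulation of step 11 now runs inside the molecule, the free phenol of the central ring adding through its ortho carbon to the β-carbon of the tethered enone (this closes the 14-membered ring and, after ring closure onto the ketone and loss of water, the pyran ring of unit 2, the chiral acid setting C4 of unit 2), and ionic hydrogenation of both 3-alkoxy-4H-chromenes then delivers the proton at C3 and the hydride at C2 from the face opposite the C4 aryl group (this sets C2 and C3 of units 1 and 2, all-cis); the closest known reactions are the acid-catalysed phenol/enone annulation to 4H-chromenes and the cis-selective silane/acid or catalytic reduction of 4-substituted flav-2-enes.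

Step 14
Reactants: 21 strap-bridged hexadeca-O-benzyl 8-bromo tetramer
Product: 22 target CNP0120618.3
Conditions: H2 (1 atm), Pd(OH)2/C, Et3N (1.5 equiv), THF/MeOH/H2O, rt
Reagents that add atoms: none
Why: Hydrogenolysis cleaves the sixteen benzyl ethers and the two benzylic C–O bonds of the strap and removes the C8 bromine (Et3N takes up HBr) without touching any stereocentre.

**Compound list**

1 | (−)-epicatechin, (2R,3R) | Oc1cc(O)c2c(c1)O[C@H](c1ccc(O)c(O)c1)[C@H](O)C2 | starting material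
2 | 5,7,3',4'-tetra-O-benzyl-(−)-epicatechin | O(Cc9ccccc9)c1cc(OCc9ccccc9)c2c(c1)O[C@H](c5ccc(OCc9ccccc9)c(OCc9ccccc9)c5)[C@H](O)C2 | intermediate
3 | 8-iodo-5,7,3',4'-tetra-O-benzyl-(−)-epicatechin | O(Cc9ccccc9)c1cc(OCc9ccccc9)c2c(c1I)O[C@H](c5ccc(OCc9ccccc9)c(OCc9ccccc9)c5)[C@H](O)C2 | intermediate
4 | (2R,3R,4S)-8-iodo-4-(2-ethoxyethoxy)-5,7,3',4'-tetra-O-benzylepicatechin | O(Cc9ccccc9)c1cc(OCc9ccccc9)c2c(c1I)O[C@H](c5ccc(OCc9ccccc9)c(OCc9ccccc9)c5)[C@H](O)[C@H]2OCCOCC | intermediate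
5 | 8-bromo-5,7,3',4'-tetra-O-benzyl-(−)-epicatechin | O(Cc9ccccc9)c1cc(OCc9ccccc9)c2c(c1Br)O[C@H](c5ccc(OCc9ccccc9)c(OCc9ccccc9)c5)[C@H](O)C2 | intermediate
6 | [8-iodo-tetra-O-benzylepicatechin]-(4β→6)-[8-bromo-tetra-O-benzylepicatechin] | O(Cc9ccccc9)c1cc(OCc9ccccc9)c2c(c1I)O[C@H](c5ccc(OCc9ccccc9)c(OCc9ccccc9)c5)[C@H](O)[C@H]2c1c(OCc9ccccc9)c(Br)c2c(c1OCc9ccccc9)C[C@@H](O)[C@@H](c5ccc(OCc9ccccc9)c(OCc9ccccc9)c5)O2 | intermediate
7 | C8-chloromagnesio bis(chloromagnesium alkoxide) of 6 | O(Cc9ccccc9)c1cc(OCc9ccccc9)c2c(c1[Mg]Cl)O[C@H](c5ccc(OCc9ccccc9)c(OCc9ccccc9)c5)[C@H](O[Mg]Cl)[C@H]2c1c(OCc9ccccc9)c(Br)c2c(c1OCc9ccccc9)C[C@@H](O[Mg]Cl)[C@@H](c5ccc(OCc9ccccc9)c(OCc9ccccc9)c5)O2 | intermediate (not isolated)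
8 | [8-formyl-tetra-O-benzylepicatechin]-(4β→6)-[8-bromo-tetra-O-benzylepicatechin] | O(Cc9ccccc9)c1cc(OCc9ccccc9)c2c(c1C=O)O[C@H](c5ccc(OCc9ccccc9)c(OCc9ccccc9)c5)[C@H](O)[C@H]2c1c(OCc9ccccc9)c(Br)c2c(c1OCc9ccccc9)C[C@@H](O)[C@@H](c5ccc(OCc9ccccc9)c(OCc9ccccc9)c5)O2 | intermediate
9 | 1,3-bis(bromomethyl)benzene | BrCc1cccc(CBr)c1 | starting material
10 | 2-hydroxy-N-methoxy-N-methylacetamide | OCC(=O)N(C)OC | starting material
11 | 2,2'-[1,3-phenylenebis(methyleneoxy)]bis(N-methoxy-N-methylacetamide) | CON(C)C(=O)COCc1cccc(COCC(=O)N(C)OC)c1 | intermediate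
12 | 4-bromo-1,2-bis(benzyloxy)benzene | Brc1ccc(OCc9ccccc9)c(OCc9ccccc9)c1 | starting material
13 | [3,4-bis(benzyloxy)phenyl]magnesium bromide | Br[Mg]c1ccc(OCc9ccccc9)c(OCc9ccccc9)c1 | intermediate (not isolated)
14 | 1,3-bis({2-[3,4-bis(benzyloxy)phenyl]-2-oxoethoxy}methyl)benzene | O=C(COCc6cccc(COCC(=O)c5ccc(OCc9ccccc9)c(OCc9ccccc9)c5)c6)c5ccc(OCc9ccccc9)c(OCc9ccccc9)c5 | intermediate
15 | 3,5-bis(benzyloxy)phenol | Oc1cc(OCc9ccccc9)cc(OCc9ccccc9)c1 | starting material
16 | 2,6-bis(benzyloxy)-4-hydroxybenzaldehyde | O=Cc1c(OCc9ccccc9)cc(O)cc1OCc9ccccc9 | intermediate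
17 | (Z)-α-alkoxy enone from 16 and one ketone of 14 | Oc1cc(OCc9ccccc9)c(/C=C(\OCc6cccc(COCC(=O)c5ccc(OCc9ccccc9)c(OCc9ccccc9)c5)c6)C(=O)c5ccc(OCc9ccccc9)c(OCc9ccccc9)c5)c(OCc9ccccc9)c1 | intermediate
18 | (4R)-3-alkoxy-4-aryl-4H-chromene of unit 1 with free central phenol and pendant strap ketone | O(Cc9ccccc9)c1cc(OCc9ccccc9)c2c(c1)OC(c5ccc(OCc9ccccc9)c(OCc9ccccc9)c5)=C(OCc6cccc(COCC(=O)c5ccc(OCc9ccccc9)c(OCc9ccccc9)c5)c6)[C@@H]2c1c(OCc9ccccc9)cc(O)cc1OCc9ccccc9 | intermediate
19 | (Z)-enone joining the strap ketone of 18 to C8 of unit 3 of the dimer | O(Cc9ccccc9)c1cc(OCc9ccccc9)c2c(c1)OC(c5ccc(OCc9ccccc9)c(OCc9ccccc9)c5)=C(OCc6cccc(CO/C(C(=O)c5ccc(OCc9ccccc9)c(OCc9ccccc9)c5)=C\c1c(OCc9ccccc9)cc(OCc9ccccc9)c3c1O[C@H](c5ccc(OCc9ccccc9)c(OCc9ccccc9)c5)[C@H](O)[C@H]3c1c(OCc9ccccc9)c(Br)c3c(c1OCc9ccccc9)C[C@@H](O)[C@@H](c5ccc(OCc9ccccc9)c(OCc9ccccc9)c5)O3)c6)[C@@H]2c1c(OCc9ccccc9)cc(O)cc1OCc9ccccc9 | intermediate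
20 | macrocyclic bis(4H-chromene): units 1 and 2 as 3-alkoxy-4-aryl-4H-chromenes bridged O3 to O3 by the 1,3-xylylene strap (14-membered ring), C4 of both units as in 22 | O(Cc9ccccc9)c1cc(OCc9ccccc9)c2c(c1)OC(c5ccc(OCc9ccccc9)c(OCc9ccccc9)c5)=C(OCc6cccc(CO4)c6)[C@@H]2c1c(OCc9ccccc9)cc2c(c1OCc9ccccc9)[C@H](c1c(OCc9ccccc9)cc(OCc9ccccc9)c3c1O[C@H](c5ccc(OCc9ccccc9)c(OCc9ccccc9)c5)[C@H](O)[C@H]3c1c(OCc9ccccc9)c(Br)c3c(c1OCc9ccccc9)C[C@@H](O)[C@@H](c5ccc(OCc9ccccc9)c(OCc9ccccc9)c5)O3)C4=C(c5ccc(OCc9ccccc9)c(OCc9ccccc9)c5)O2 | intermediate (not isolated)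
21 | hexadeca-O-benzyl, 8-bromo (unit 4), O3(unit 1)/O3(unit 2) 1,3-xylylene-bridged derivative of 22; all stereocentres as in 22 | O(Cc9ccccc9)c1cc(OCc9ccccc9)c2c(c1)O[C@H](c5ccc(OCc9ccccc9)c(OCc9ccccc9)c5)[C@H](OCc6cccc(CO4)c6)[C@@H]2c1c(OCc9ccccc9)cc2c(c1OCc9ccccc9)[C@H](c1c(OCc9ccccc9)cc(OCc9ccccc9)c3c1O[C@H](c5ccc(OCc9ccccc9)c(OCc9ccccc9)c5)[C@H](O)[C@H]3c1c(OCc9ccccc9)c(Br)c3c(c1OCc9ccccc9)C[C@@H](O)[C@@H](c5ccc(OCc9ccccc9)c(OCc9ccccc9)c5)O3)[C@H]4[C@H](c5ccc(OCc9ccccc9)c(OCc9ccccc9)c5)O2 | intermediate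
22 | target; unit 1 (2R,3R,4R), unit 2 (2S,3S,4R), unit 3 (2R,3R,4S), unit 4 (2R,3R) | Oc1cc(O)c2c(c1)O[C@H](c1ccc(O)c(O)c1)[C@H](O)[C@@H]2c1c(O)cc2c(c1O)[C@H](c1c(O)cc(O)c3c1O[C@H](c1ccc(O)c(O)c1)[C@H](O)[C@H]3c1c(O)cc3c(c1O)C[C@@H](O)[C@@H](c1ccc(O)c(O)c1)O3)[C@H](O)[C@H](c1ccc(O)c(O)c1)O2 | target

**Totals.** 14 steps. Longest linear sequence: 8 steps (steps 1, 2, 3, 5, 6, 12, 13, 14, from (−)-epicatechin).

**Three steps most likely to fail, each with one fallback**

Step 13 is the riskiest. A 14-membered ring must close while a tetra-ortho-substituted diarylmethine is formed, the chiral acid may be mismatched with the chirality already present, and CF3CO2H may attack the 4β→6 bond or the benzylic C2–O1 bonds. The fallback gives up the ring closure through the strap and joins the two halves as separate molecules. It sets out from aldehyde 8 and chromene 18. Aldehyde 8 is condensed (KOH, EtOH/THF) with 2-(benzyloxy)-1-[3,4-bis(benzyloxy)phenyl]ethan-1-one F5, made from Grignard reagent 13 and 2-(benzyloxy)-N-methoxy-N-methylacetamide, to give the dimer-derived (Z)-α-benzyloxy enone F6. Phenol 18 and F6 are annulated with the chiral acid (the enantiomer that gives the drawn configuration at C4 of unit 2) to the open bis(4H-chromene) F7. Et3SiH/CF3CO2H at −40 °C reduces F7 to the ketone-armed protected tetramer F8, which carries the unused ketone arm on O3 of unit 1. Hydrogenolysis as in step 14 removes that arm with the benzyl groups and the bromine, and the route is rejoined at 22.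

Step 11 may be too slow, because the enone is deactivated by the para-hydroxyl and both partners are hindered, or it may give low enantioselectivity. The fallback forms the crowded C3–C4 bond from a quinone methide instead of an enone. It sets out from 16, 15 and 14. Bis-ketone 14 is converted (t-BuMe2SiOTf, Et3N) into its (Z,Z)-bis(tert-butyldimethylsilyl enol ether) F3. Aldehyde 16 and phenol 15 are condensed under (R)-3,3'-bis(2,4,6-triisopropylphenyl)-1,1'-binaphthyl-2,2'-diyl N-(trifluoromethanesulfonyl)phosphoramide to the ring-A ortho-quinone methide F4 (not isolated). An excess of F3 traps it by Mukaiyama–Michael addition and ring closure. Loss of silanol and a mild acidic work-up, which returns the far ketone, give 18.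

Step 10 may stall, because 16 is a doubly ortho-substituted, strongly deactivated aldehyde. The fallback masks the phenol and uses the base-mediated condensation. It sets out from 16. MOMCl/i-Pr2NEt gives 2,6-bis(benzyloxy)-4-(methoxymethoxy)benzaldehyde F1. KOH-mediated Claisen–Schmidt condensation with excess 14 gives the enone MOM ether F2. HCl in MeOH removes the MOM group and the route is rejoined at 17.

**Further compounds**

F1 | step 10 | 2,6-bis(benzyloxy)-4-(methoxymethoxy)benzaldehyde | O=Cc1c(OCc9ccccc9)cc(OCOC)cc1OCc9ccccc9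
F2 | step 10 | 4-O-methoxymethyl ether of enone 17 | COCOc1cc(OCc9ccccc9)c(/C=C(\OCc6cccc(COCC(=O)c5ccc(OCc9ccccc9)c(OCc9ccccc9)c5)c6)C(=O)c5ccc(OCc9ccccc9)c(OCc9ccccc9)c5)c(OCc9ccccc9)c1
F3 | step 11 | (Z,Z)-bis(tert-butyldimethylsilyl enol ether) of 14 | CC(C)(C)[Si](C)(C)O/C(c5ccc(OCc9ccccc9)c(OCc9ccccc9)c5)=C\OCc6cccc(CO/C=C(\O[Si](C)(C)C(C)(C)C)c5ccc(OCc9ccccc9)c(OCc9ccccc9)c5)c6
F4 | step 11 | 3,5-bis(benzyloxy)-6-{[2,6-bis(benzyloxy)-4-hydroxyphenyl]methylidene}cyclohexa-2,4-dien-1-one (alkene geometry not fixed, not isolated) | O=C1C=C(OCc9ccccc9)C=C(OCc9ccccc9)C1=Cc1c(OCc9ccccc9)cc(O)cc1OCc9ccccc9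
F5 | step 13 | 2-(benzyloxy)-1-[3,4-bis(benzyloxy)phenyl]ethan-1-one | O=C(COCc9ccccc9)c5ccc(OCc9ccccc9)c(OCc9ccccc9)c5
F6 | step 13 | (Z)-2-(benzyloxy)-1-[3,4-bis(benzyloxy)phenyl]-3-(C8 of unit 3 of dimer 8)prop-2-en-1-one | O=C(c5ccc(OCc9ccccc9)c(OCc9ccccc9)c5)/C(OCc9ccccc9)=C/c1c(OCc9ccccc9)cc(OCc9ccccc9)c3c1O[C@H](c5ccc(OCc9ccccc9)c(OCc9ccccc9)c5)[C@H](O)[C@H]3c1c(OCc9ccccc9)c(Br)c3c(c1OCc9ccccc9)C[C@@H](O)[C@@H](c5ccc(OCc9ccccc9)c(OCc9ccccc9)c5)O3
F7 | step 13 | open bis(4H-chromene): unit 2 chromene with 3-O-benzyl, unit 1 chromene with the ketone arm on O3 | O(Cc9ccccc9)c1cc(OCc9ccccc9)c2c(c1)OC(c5ccc(OCc9ccccc9)c(OCc9ccccc9)c5)=C(OCc6cccc(COCC(=O)c5ccc(OCc9ccccc9)c(OCc9ccccc9)c5)c6)[C@@H]2c1c(OCc9ccccc9)cc2c(c1OCc9ccccc9)[C@H](c1c(OCc9ccccc9)cc(OCc9ccccc9)c3c1O[C@H](c5ccc(OCc9ccccc9)c(OCc9ccccc9)c5)[C@H](O)[C@H]3c1c(OCc9ccccc9)c(Br)c3c(c1OCc9ccccc9)C[C@@H](O)[C@@H](c5ccc(OCc9ccccc9)c(OCc9ccccc9)c5)O3)C(OCc9ccccc9)=C(c5ccc(OCc9ccccc9)c(OCc9ccccc9)c5)O2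
F8 | step 13 | protected all-cis tetramer with 3-O-benzyl on unit 2 and the ketone arm on O3 of unit 1 | O(Cc9ccccc9)c1cc(OCc9ccccc9)c2c(c1)O[C@H](c5ccc(OCc9ccccc9)c(OCc9ccccc9)c5)[C@H](OCc6cccc(COCC(=O)c5ccc(OCc9ccccc9)c(OCc9ccccc9)c5)c6)[C@@H]2c1c(OCc9ccccc9)cc2c(c1OCc9ccccc9)[C@H](c1c(OCc9ccccc9)cc(OCc9ccccc9)c3c1O[C@H](c5ccc(OCc9ccccc9)c(OCc9ccccc9)c5)[C@H](O)[C@H]3c1c(OCc9ccccc9)c(Br)c3c(c1OCc9ccccc9)C[C@@H](O)[C@@H](c5ccc(OCc9ccccc9)c(OCc9ccccc9)c5)O3)[C@H](OCc9ccccc9)[C@H](c5ccc(OCc9ccccc9)c(OCc9ccccc9)c5)O2
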